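**Plan**
- Retrosynthetic cuts: the three O–benzyl bonds; the C–H bond at the tertiary carbon of the C7 isobutyl group (back to an O–C(CH3)2 bond, a 2,2-dimethyldihydropyran fused to trione ring A); the C7'–isopropyl bond; the C7'=C bond to trione ring B; the C7–CH2 and O–C(CH3)2 bonds of the dihydropyran (retro-[4+2] to an arylidene trione and isobutene); the C7=C bond to ring A. What remains is a tribenzylated diformyl hexanoylphloroglucinol and syncarpic acid (used twice).
- Forward order: phloroglucinol is acylated, diformylated and benzylated; ring A is attached by Knoevenagel condensation; the dihydropyran closes in the cycloaddition with isobutene; ring B is attached by a second Knoevenagel condensation; isopropyl is added at C7'; the pyran is opened by ionic hydrogenation; the benzyl groups are removed.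
- Enabling feature: C7 (the methine bearing isobutyl) carries CH2–CH(CH3)2, which is isobutene plus one hydrogen. The tertiary carbon of that chain and an enol oxygen of ring A are the two ends of the six-atom chain O–C=C–C7–CH2–C(CH3)2, so they can be joined in a six-membered ring that a 1-oxadiene (the arylidene trione) and isobutene assemble in one [4+2] step.
- Stereochemistry: C7 (R) comes from the catalyst-controlled cycloaddition (chiral bis(oxazoline) complex of divalent copper); C7' (R) comes from a catalyst-controlled conjugate addition of diisopropylzinc (chiral phosphoramidite, copper). No phenol is free until the last step, so neither centre can be lost by retro-Michael cleavage.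

Key step: step 7

Remark: the absolute sense of induction in the two catalytic asymmetric steps (7 and 9) cannot be predicted with certainty; the route is written for the ligand enantiomers that give (R) at both centres.

**Route**

Step 1
Reactants: 1 phloroglucinol; 2 hexanoyl chloride
Product: 3 1-(2,4,6-trihydroxyphenyl)hexan-1-one
Conditions: AlCl3 (4 equiv), PhNO2–CH2Cl2, 0 °C → 45 °C; aq. HCl work-up
Reagents that add atoms: none
Why: Friedel–Crafts acylation of the electron-rich triol stops after one acyl group because the aluminium-chelated aryl ketone deactivates the ring toward a second.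

Step 2
Reactants: 3 1-(2,4,6-trihydroxyphenyl)hexan-1-one
Product: 5 5-hexanoyl-2,4,6-trihydroxybenzene-1,3-dicarbaldehyde, via bis(α-chloro ether) 4 (not isolated)
Conditions: Cl2CHOMe (4 equiv), TiCl4 (6 equiv), CH2Cl2, −10 °C → rt; then ice/aq. HCl
Reagents that add atoms: dichloromethyl methyl ether, COC(Cl)Cl; water, O
Why: Rieche formylation, in which the TiCl4-activated dichloromethyl ether substitutes the only two free ring positions (each activated by three oxygen donors) and the α-chloro ethers are hydrolysed to aldehydes on aqueous work-up.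

Step 3
Reactants: 5 5-hexanoyl-2,4,6-trihydroxybenzene-1,3-dicarbaldehyde
Product: 6 2,4,6-tris(benzyloxy)-5-hexanoylbenzene-1,3-dicarbaldehyde
Conditions: BnBr (4.5 equiv), K2CO3 (5 equiv), DMF, 60 °C
Reagents that add atoms: benzyl bromide, BrCc1ccccc1
Why: Williamson etherification of the three acidic, carbonyl-flanked phenols on oxygen (every ring carbon is substituted); benzyl is chosen because it withstands the Lewis acid of step 7 and the acid of step 10 and leaves by neutral hydrogenolysis.

Step 4
Reactants: 7 1-(2,4,6-trihydroxyphenyl)ethan-1-one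
Product: 8 acetylsyncarpic acid (2-acetyl-3-hydroxy-4,4,6,6-tetramethylcyclohex-2-ene-1,5-dione)
Conditions: MeI (8 equiv), NaOMe (6 equiv), MeOH, 0 °C → reflux; aq. HCl work-up
Reagents that add atoms: methyl iodide, CI
Why: Exhaustive C-methylation of the acylphloroglucinol under methoxide (dearomatising geminal dimethylation at both unsubstituted ring carbons) is the standard entry to the tetramethylated trione skeleton.

Step 5
Reactants: 8 acetylsyncarpic acid
Product: 9 syncarpic acid (enol form of 2,2,4,4-tetramethylcyclohexane-1,3,5-trione)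
Conditions: 6 M aq. HCl, reflux
Reagents that add atoms: none
Why: Acid-promoted retro-Claisen deacylation of the exocyclic acetyl group of a 2-acyl-1,3-dione, the ring carbonyls being shielded by the gem-dimethyl groups.

Step 6
Reactants: 6 2,4,6-tris(benzyloxy)-5-hexanoylbenzene-1,3-dicarbaldehyde; 9 syncarpic acid
Product: 10 2,4,6-tris(benzyloxy)-3-hexanoyl-5-[(3,3,5,5-tetramethyl-2,4,6-trioxocyclohexylidene)methyl]benzaldehyde
Conditions: 9 (0.5 equiv relative to 6), ethylenediammonium diacetate (10 mol%), 4 Å MS, CH2Cl2, rt → 40 °C; surplus 6 recovered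
Reagents that add atoms: none
Why: Knoevenagel condensation of a non-enolisable aryl aldehyde with the cyclic 1,3-dione; the two formyl groups of 6 are equivalent, so limiting 9 should give mainly the mono-adduct, and the twisted di-ortho-substituted arylidene resists Michael addition of a second dione.

Step 7
Reactants: 10 mono(arylidene trione) aldehyde; 11 isobutene
Product: 12 2,4,6-tris(benzyloxy)-3-hexanoyl-5-[(4R)-2,2,6,6,8,8-hexamethyl-5,7-dioxo-3,4,5,6,7,8-hexahydro-2H-chromen-4-yl]benzaldehyde
Conditions: isobutene (10 equiv, condensed in), CuCl2 (10 mol%), AgSbF6 (20 mol%), t-Bu-BOX [2,2'-(propane-2,2-diyl)bis(4-tert-butyl-4,5-dihydrooxazole), 11 mol%; ligand enantiomer chosen for the (4R) product], 4 Å MS, CH2Cl2, −40 °C → 0 °C, sealed vessel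
Reagents that add atoms: none
Why: Proposed new method: cationic divalent copper binds the flanking trione carbonyl that lies syn to C7–H (the two flanking carbonyls of a cyclic 1,3-dione point apart and cannot chelate one metal, and the other lone pairs are blocked by the gem-dimethyl groups and the twisted aryl ring), which lowers the LUMO of the O=C–C=C7 oxadiene; the CH2 terminus of isobutene then bonds to C7 while positive charge builds on its tertiary carbon, and the bound carbonyl oxygen captures that carbon in an asynchronous inverse-electron-demand [4+2] cycloaddition. The closest known reactions are the uncatalysed, racemic oxa-Diels–Alder additions of alkylidene syncarpic acids and other 2-alkylidene-1,3-diones to 1,1-disubstituted alkenes, and the copper bis(oxazoline)-catalysed enantioselective hetero-Diels–Alder reactions of oxadienes with enol ethers and carbonyl–ene reactions of isobutene. The dihydropyran ring closes in the cycloaddition itself, the C7–CH2 bond leading and the O–C(CH3)2 bond following as a six-membered closure of oxygen onto the incipient tertiary cation; a 2-methylallyl ene product, should it form, is cyclised to the same ring by the Lewis acid. The new stereocentre C7 (C4 of the chromene) is set under catalyst control, one tert-butyl group of the C2-symmetric ligand covering one face of C7 so that isobutene adds to the other and gives (R). The step needs enantiofacial selectivity, which rests on the single copper binding site that the substrate leaves open, and regioselectivity, which the polarity of isobutene secures (CH2 to carbon, tertiary carbon to oxygen). The free formyl group, an electron-rich aryl aldehyde flanked by two benzyloxy groups, is not expected to undergo a carbonyl–ene reaction with isobutene under these conditions.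

Step 8
Reactants: 12 dihydropyran-fused adduct; 9 syncarpic acid
Product: 13 2-({2,4,6-tris(benzyloxy)-3-hexanoyl-5-[(4R)-2,2,6,6,8,8-hexamethyl-5,7-dioxo-3,4,5,6,7,8-hexahydro-2H-chromen-4-yl]phenyl}methylidene)-4,4,6,6-tetramethylcyclohexane-1,3,5-trione
Conditions: 9 (1.2 equiv), ethylenediammonium diacetate (20 mol%), 4 Å MS, CH2Cl2, rt → 40 °C
Reagents that add atoms: none
Why: Knoevenagel condensation as in step 6 on the only remaining formyl group; the buffered amine catalyst leaves the vinylogous ester ring and the non-acidic C4–H stereocentre untouched.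

Step 9
Reactants: 13 arylidene trione; 14 diisopropylzinc
Product: 16 (4R)-4-{2,4,6-tris(benzyloxy)-3-hexanoyl-5-[(1R)-1-(2-hydroxy-3,3,5,5-tetramethyl-4,6-dioxocyclohex-1-en-1-yl)-2-methylpropyl]phenyl}-2,2,6,6,8,8-hexamethyl-3,4-dihydro-2H-chromene-5,7(6H,8H)-dione, via isopropylzinc enolate 15 (not isolated)
Conditions: i-Pr2Zn (2 equiv), Cu(OTf)2 (5 mol%), 1,1'-binaphthalene-2,2'-diyl N,N-bis(1-phenylethyl)phosphoramidite (10 mol%; the diastereomer with both phenylethyl centres opposite in descriptor to the binaphthyl axis, as the enantiomer appropriate for (R) at C7'), toluene, −40 °C → −20 °C; then 1 M aq. HCl, 0 °C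
Reagents that add atoms: none
Why: Copper-catalysed asymmetric conjugate addition of a dialkylzinc to a doubly activated alkylidene 1,3-dicarbonyl compound (the reaction type known for alkylidene malonates and alkylidene Meldrum's acids): the phosphoramidite complex of monovalent copper formed in situ delivers isopropyl to one face of the arylidene and sets C7' (R) under catalyst control, the existing centre being too remote to compete, and the zinc enolate is protonated on work-up.

Step 10
Reactants: 16 conjugate adduct
Product: 17 1-{2,4,6-tris(benzyloxy)-3-[(1R)-1-(2-hydroxy-3,3,5,5-tetramethyl-4,6-dioxocyclohex-1-en-1-yl)-3-methylbutyl]-5-[(1R)-1-(2-hydroxy-3,3,5,5-tetramethyl-4,6-dioxocyclohex-1-en-1-yl)-2-methylpropyl]phenyl}hexan-1-one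
Conditions: Et3SiH (3 equiv), CF3CO2H–CH2Cl2 (1:4), 0 °C
Reagents that add atoms: none
Why: Ionic hydrogenation: protonation of the vinylogous ester carbonyl ionises the tertiary alkyl–oxygen bond (as in acid cleavage of a tert-butyl ester) and the tertiary cation, or the alkenes in equilibrium with it, takes hydride from the silane to leave the isobutyl group and the free enol, while the benzyl ethers keep the phenol oxygens from capturing the cation and hold the hexanoyl carbonyl twisted and unreactive, and neither stereocentre is involved.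

Step 11
Reactants: 17 tri-O-benzyl derivative of the target
Product: 18 target, (R) at C7 and (R) at C7'
Conditions: H2 (1 atm), Pd/C (10 wt% palladium on carbon), EtOAc, rt
Reagents that add atoms: none
Why: Hydrogenolysis of the three aryl benzyl ethers over palladium under neutral conditions, which the hydrogen-bonded aryl ketone, the enolised triones and both stereocentres tolerate.

**Compound list**

1 | phloroglucinol (benzene-1,3,5-triol) | Oc1cc(O)cc(O)c1 | starting material
2 | hexanoyl chloride | CCCCCC(=O)Cl | starting material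
3 | 1-(2,4,6-trihydroxyphenyl)hexan-1-one | CCCCCC(=O)c1c(O)cc(O)cc1O | intermediate
4 | 1-{3,5-bis[chloro(methoxy)methyl]-2,4,6-trihydroxyphenyl}hexan-1-one (bis(α-chloro ether), held as its titanium phenoxide, diastereomer mixture) | CCCCCC(=O)c1c(O)c(C(Cl)OC)c(O)c(C(Cl)OC)c1O | intermediate (not isolated)
5 | 5-hexanoyl-2,4,6-trihydroxybenzene-1,3-dicarbaldehyde | CCCCCC(=O)c1c(O)c(C=O)c(O)c(C=O)c1O | intermediate
6 | 2,4,6-tris(benzyloxy)-5-hexanoylbenzene-1,3-dicarbaldehyde | CCCCCC(=O)c1c(OCc2ccccc2)c(C=O)c(OCc2ccccc2)c(C=O)c1OCc1ccccc1 | intermediate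
7 | 1-(2,4,6-trihydroxyphenyl)ethan-1-one (2,4,6-trihydroxyacetophenone) | CC(=O)c1c(O)cc(O)cc1O | starting material
8 | acetylsyncarpic acid (2-acetyl-3-hydroxy-4,4,6,6-tetramethylcyclohex-2-ene-1,5-dione) | CC(=O)C1=C(O)C(C)(C)C(=O)C(C)(C)C1=O | intermediate
9 | syncarpic acid (5-hydroxy-2,2,6,6-tetramethylcyclohex-4-ene-1,3-dione) | CC1(C)C(O)=CC(=O)C(C)(C)C1=O | intermediate
10 | 2,4,6-tris(benzyloxy)-3-hexanoyl-5-[(3,3,5,5-tetramethyl-2,4,6-trioxocyclohexylidene)methyl]benzaldehyde | CCCCCC(=O)c1c(OCc2ccccc2)c(C=C2C(=O)C(C)(C)C(=O)C(C)(C)C2=O)c(OCc2ccccc2)c(C=O)c1OCc1ccccc1 | intermediate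
11 | isobutene (2-methylpropene) | CC(C)=C | starting material
12 | 2,4,6-tris(benzyloxy)-3-hexanoyl-5-[(4R)-2,2,6,6,8,8-hexamethyl-5,7-dioxo-3,4,5,6,7,8-hexahydro-2H-chromen-4-yl]benzaldehyde | CCCCCC(=O)c1c(OCc2ccccc2)c([C@H]2CC(C)(C)OC3=C2C(=O)C(C)(C)C(=O)C3(C)C)c(OCc2ccccc2)c(C=O)c1OCc1ccccc1 | intermediate
13 | 2-({2,4,6-tris(benzyloxy)-3-hexanoyl-5-[(4R)-2,2,6,6,8,8-hexamethyl-5,7-dioxo-3,4,5,6,7,8-hexahydro-2H-chromen-4-yl]phenyl}methylidene)-4,4,6,6-tetramethylcyclohexane-1,3,5-trione | CCCCCC(=O)c1c(OCc2ccccc2)c([C@H]2CC(C)(C)OC3=C2C(=O)C(C)(C)C(=O)C3(C)C)c(OCc2ccccc2)c(C=C2C(=O)C(C)(C)C(=O)C(C)(C)C2=O)c1OCc1ccccc1 | intermediate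
14 | diisopropylzinc | CC(C)[Zn]C(C)C | starting material
15 | isopropylzinc enolate of 16 (O–Zn–isopropyl on the ring B enolate oxygen; (4R), (1R)) | CCCCCC(=O)c1c(OCc2ccccc2)c([C@H]2CC(C)(C)OC3=C2C(=O)C(C)(C)C(=O)C3(C)C)c(OCc2ccccc2)c([C@H](C2=C(O[Zn]C(C)C)C(C)(C)C(=O)C(C)(C)C2=O)C(C)C)c1OCc1ccccc1 | intermediate (not isolated)
16 | (4R)-4-{2,4,6-tris(benzyloxy)-3-hexanoyl-5-[(1R)-1-(2-hydroxy-3,3,5,5-tetramethyl-4,6-dioxocyclohex-1-en-1-yl)-2-methylpropyl]phenyl}-2,2,6,6,8,8-hexamethyl-3,4-dihydro-2H-chromene-5,7(6H,8H)-dione | CCCCCC(=O)c1c(OCc2ccccc2)c([C@H]2CC(C)(C)OC3=C2C(=O)C(C)(C)C(=O)C3(C)C)c(OCc2ccccc2)c([C@H](C2=C(O)C(C)(C)C(=O)C(C)(C)C2=O)C(C)C)c1OCc1ccccc1 | intermediate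
17 | tri-O-benzyl derivative of the target ((1R)-3-methylbutyl arm and (1R)-2-methylpropyl arm, both enols free) | CCCCCC(=O)c1c(OCc2ccccc2)c([C@@H](CC(C)C)C2=C(O)C(C)(C)C(=O)C(C)(C)C2=O)c(OCc2ccccc2)c([C@H](C2=C(O)C(C)(C)C(=O)C(C)(C)C2=O)C(C)C)c1OCc1ccccc1 | intermediate
18 | target ((R) at C7, (R) at C7') | CCCCCC(=O)c1c(O)c([C@@H](CC(C)C)C2=C(O)C(C)(C)C(=O)C(C)(C)C2=O)c(O)c([C@H](C2=C(O)C(C)(C)C(=O)C(C)(C)C2=O)C(C)C)c1O | target

**Step count and risks**

Total: 11 steps. Longest linear sequence: 9 steps (1, 2, 3, 6, 7, 8, 9, 10, 11) from phloroglucinol; syncarpic acid is made in 2 steps (4, 5) and used in steps 6 and 8.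

Steps most likely to fail:

1. Step 7 (proposed new method). The risks are poor enantiofacial selectivity, because the trione offers copper only one-point binding; sequestration of the catalyst at the formyl/benzyloxy chelating site; and acid-induced oligomerisation of isobutene. Fallback (known chemistry), setting out from 10: the cycloaddition is run without catalyst (excess isobutene, toluene, 80 °C, sealed tube), which is the established thermal oxa-Diels–Alder reaction of alkylidene syncarpic acids with 1,1-disubstituted alkenes. It should give the racemic adduct, that is 12 together with its mirror image, the (4S)-adduct F1. The two are separated by preparative chromatography on a chiral stationary phase, and the route is rejoined at 12.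

2. Step 9. The risks are transfer of a β-hydride from the isopropyl reagent instead of the alkyl group, sluggish addition to the crowded arylidene, and insufficient catalyst control of the C7' face. Fallback, setting out from 13: a rhodium-catalysed asymmetric 1,4-addition (Hayashi–Miyaura reaction) of potassium isopropenyltrifluoroborate, with [RhCl(C2H4)2]2 and a chiral diene ligand (Et3N, toluene–H2O, 60 °C), should give the isopropenyl adduct F2. Hydrogenation of its 1,1-disubstituted alkene with RhCl(PPh3)3 under H2 (benzyl ethers and the tetrasubstituted enol ether survive) returns the route to 16.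

3. Step 10. The risks are re-closure of the tertiary cation on the enol oxygen outrunning hydride capture, reduction of the hexanoyl carbonyl by the silane, and debenzylative capture of the cation by the neighbouring benzyloxy oxygen. Fallback, setting out from 16: TMSOTf and 2,6-lutidine in CH2Cl2 at 0 °C ionise the tertiary alkyl–oxygen bond and remove a proton (the counterpart of the silyl triflate cleavage of tert-butyl esters). A methanolic K2CO3 work-up then frees the enols to give the ring-opened 2-methylallyl bis-enol F3 and its 2-methylprop-1-enyl isomer F4. Hydrogen over Pd/C in EtOAc saturates either alkene and removes the three benzyl groups in the same operation, so the route is rejoined at 18 without passing through 17.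

**Further compounds**

F1 | step 7 | 2,4,6-tris(benzyloxy)-3-hexanoyl-5-[(4S)-2,2,6,6,8,8-hexamethyl-5,7-dioxo-3,4,5,6,7,8-hexahydro-2H-chromen-4-yl]benzaldehyde (enantiomer of 12) | CCCCCC(=O)c1c(OCc2ccccc2)c([C@@H]2CC(C)(C)OC3=C2C(=O)C(C)(C)C(=O)C3(C)C)c(OCc2ccccc2)c(C=O)c1OCc1ccccc1
F2 | step 9 | (4R)-4-{2,4,6-tris(benzyloxy)-3-hexanoyl-5-[(1R)-1-(2-hydroxy-3,3,5,5-tetramethyl-4,6-dioxocyclohex-1-en-1-yl)-2-methylprop-2-en-1-yl]phenyl}-2,2,6,6,8,8-hexamethyl-3,4-dihydro-2H-chromene-5,7(6H,8H)-dione | CCCCCC(=O)c1c(OCc2ccccc2)c([C@H]2CC(C)(C)OC3=C2C(=O)C(C)(C)C(=O)C3(C)C)c(OCc2ccccc2)c([C@H](C2=C(O)C(C)(C)C(=O)C(C)(C)C2=O)C(C)=C)c1OCc1ccccc1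
F3 | step 10 | 1-{2,4,6-tris(benzyloxy)-3-[(1R)-1-(2-hydroxy-3,3,5,5-tetramethyl-4,6-dioxocyclohex-1-en-1-yl)-3-methylbut-3-en-1-yl]-5-[(1R)-1-(2-hydroxy-3,3,5,5-tetramethyl-4,6-dioxocyclohex-1-en-1-yl)-2-methylpropyl]phenyl}hexan-1-one | CCCCCC(=O)c1c(OCc2ccccc2)c([C@@H](CC(C)=C)C2=C(O)C(C)(C)C(=O)C(C)(C)C2=O)c(OCc2ccccc2)c([C@H](C2=C(O)C(C)(C)C(=O)C(C)(C)C2=O)C(C)C)c1OCc1ccccc1
F4 | step 10 | 1-{2,4,6-tris(benzyloxy)-3-[(1R)-1-(2-hydroxy-3,3,5,5-tetramethyl-4,6-dioxocyclohex-1-en-1-yl)-3-methylbut-2-en-1-yl]-5-[(1R)-1-(2-hydroxy-3,3,5,5-tetramethyl-4,6-dioxocyclohex-1-en-1-yl)-2-methylpropyl]phenyl}hexan-1-one | CCCCCC(=O)c1c(OCc2ccccc2)c([C@@H](C=C(C)C)C2=C(O)C(C)(C)C(=O)C(C)(C)C2=O)c(OCc2ccccc2)c([C@H](C2=C(O)C(C)(C)C(=O)C(C)(C)C2=O)C(C)C)c1OCc1ccccc1
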